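Readings and results come from a simulation from invented constants; noise was put on by code.

Take equal rates on the two mirror images as the zero of the scale: both substrates then fall together, and every excess stays at nil. I measured the departure from that zero before choosing the next run.

all flasks: left-handed substrate 0.80 M; right-handed substrate 0.80 M; precatalyst 0.80 mM
- larch: coupling partner 0.59 M; run made earlier
- oak: coupling partner 1.3 M; run made earlier
- flask: coupling partner 0.880 M; time 2.5 d

| run | time / h | left-handed substrate / % | right-handed substrate / % | left-handed product / % |
|---|---|---|---|---|
| larch | 10.0 | 48.8 | 49.5 | 2.0 |
| larch | 20.0 | 47.1 | 48.9 | 2.9 |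
| larch | 30.0 | 45.4 | 48.8 | 4.1 |
| larch | 40.0 | 43.5 | 46.7 | 5.9 |
| larch | 50.0 | 43.5 | 47.7 | 6.2 |
| oak | 4.00 | 48.2 | 49.6 | 0.4 |
| oak | 12.0 | 43.8 | 47.8 | 6.2 |
| oak | 20.0 | 39.4 | 45.7 | 11.2 |
| oak | 30.0 | 35.0 | 44.4 | 14.0 |
| oak | 50.0 | 30.4 | 43.1 | 19.2 |

(standard deviation of a reading: 0.5 percentage points)

- free catalyst is single-handed; left-handed substrate and right-handed substrate are mirror images of each other, charged as a racemate, each of them at the stated concentration
- the numbers in the tables scatter with a standard deviation of 0.5 percentage points
- an excess is the difference of the two amounts in percent of their sum
- an excess is below zero if the other one leads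

- part of the left-handed substrate and right-handed substrate charged together that has reacted at 2.5 d
- excess of left-handed product over right-handed product in the product at 2.5 d
- excess of right-handed substrate over left-handed substrate among what is left of the two at 2.5 d

Oak's last row gave me 3.35 for the selectivity factor, the logarithm of the left-handed fraction left over the logarithm of the right-handed fraction left, with 1 as the zero case. Larch read 2.96, but its right-handed loss was 2.3 percentage points against a scatter of 0.5 points, so I carried oak's value. The two readings suggested that more partner buys distance, not selectivity, so I kept the other charges and set the partner between the runs, for 2.5 d.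

The distance still needed reckoning. By 50.0 h, the logarithmic left-handed loss read 0.139 in larch and 0.498 in oak, which reads as an apparent partner order of 1.61. Scaling to this flask's partner and, generously, in proportion to time, I got 0.318. That estimate put 72.7% of the left-handed charge as remaining in this flask, and dividing the logarithmic loss by the selectivity factor put 90.9% of the right-handed charge as remaining. My figures were therefore 18.2% reacted, a product excess of 50.0% and a substrate excess of 11.1%.

The forecast, reading “a kinetic resolution in which the left-handed substrate reacts faster”, gave 17%, 46% and 9.5%.

The flask gave 17.6%, 48.2% and 10.3%.

    coupling partner + free catalyst + left-handed substrate → free catalyst + left-handed product (k = 120 /M²/h)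
    coupling partner + free catalyst + right-handed substrate → free catalyst + right-handed product (k = 38.0 /M²/h)
    free catalyst → spent catalyst (k = 0.130 /h)
    coupling partner + precatalyst → free catalyst + spent reagent (k = 0.0220 /M/h)

The flask kept 74% of its left-handed charge; through the carried selectivity factor that means 91.4% of the right-handed charge, and it kept 91%. A neighbouring flask, charged with 0.0014 M of precatalyst and otherwise unchanged, kept 64% of its left-handed charge. The same step gave 87.5% of the right-handed charge, hence a substrate excess of 15.5%. That neighbour kept 87% of its right-handed charge, reached 24.6% reacted with a product excess of 46.4%, and stood at a substrate excess of 15.1%.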